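Retrosynthesis: HBr is added back across the exocyclic C5=CBr2 alkene to give a C5–CBr3 butenolide. Its C5–C(exo) bond is then cut to a 2-silyloxyfuran and CBr4, whose carbon keeps two of its four bromines in the target.
The lactone bonds O1–C5 and C4–Br are cut together to give 2-butylbuta-2,3-dienoic acid. The allene C2=C3 bond is cut by a Wittig disconnection to a hexanoate ylide and ketene.
Enabling feature: in the furanone ring, C4 (Br) lies between C3 (butyl, bonded to carbonyl C2) and the O-bearing C5. This is the central carbon of an allene with butyl and CO2H at one end and CH2 at the other.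
Forward: the C6 ylide and C2 ketene are joined, the only ring is closed by bromolactonisation, C5 is activated as the silyloxyfuran, the last carbon is grafted from CBr4, and HBr is expelled.
Stereochemistry: the target has no stereocentre and the =CBr2 group has no E/Z isomers. The racemic centres of early and late intermediates are all erased.

Key step: step 5

Remark: commercial ethyl 2-bromohexanoate is taken as the racemate, which does not matter because its stereocentre becomes the planar ylide carbon.

Step 1
Reactants: 1 ethyl 2-bromohexanoate (racemic)
Product: 2 (1-ethoxy-1-oxohexan-2-yl)triphenylphosphonium bromide (racemic)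
Conditions: PPh3 (1.05 equiv), toluene, 100 °C, 36 h; filter, wash with Et2O
Reagents that add atoms: triphenylphosphine, c1ccc(cc1)P(c1ccccc1)c1ccccc1
Why: SN2 quaternisation of triphenylphosphine by an α-bromo ester (first half of the standard stabilised-ylide preparation), in which the adjacent carbonyl accelerates displacement at the secondary carbon and separation of the salt from hot toluene drives the slow reaction to completion.

Step 2
Reactants: 2 (1-ethoxy-1-oxohexan-2-yl)triphenylphosphonium bromide
Product: 3 ethyl 2-(triphenyl-λ5-phosphanylidene)hexanoate
Conditions: 1 M aq NaOH, CH2Cl2, 0 °C to rt, 15 min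
Reagents that add atoms: none
Why: Acid–base formation of a stabilised Wittig ylide, in which the α-proton of the ester-bearing phosphonium salt is acidic enough for cold dilute hydroxide and the ylide passes into CH2Cl2 before ester or P–C hydrolysis can set in, the stereocentre of 2 disappearing here.

Step 3
Reactants: 3 ethyl 2-(triphenyl-λ5-phosphanylidene)hexanoate; 4 acetyl chloride
Product: 6 ethyl 2-butylbuta-2,3-dienoate, via ketene 5 (not isolated)
Conditions: Et3N (1.1 equiv), CH2Cl2, 0 °C, slow addition of 4 (1.05 equiv), then rt, 12 h; pentane trituration
Reagents that add atoms: none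
Why: Wittig olefination of a ketene (the standard allenoate synthesis from stabilised ylides and acid chlorides), in which Et3N dehydrochlorinates 4 to 5, the ylide carbon takes the ketene carbonyl and cycloreversion of the oxaphosphetane gives the C=C=C unit, while the hydrogen-free ylide carbon cannot be diverted into a stable acyl ylide.

Step 4
Reactants: 6 ethyl 2-butylbuta-2,3-dienoate
Product: 8 2-butylbuta-2,3-dienoic acid, via lithium 2-butylbuta-2,3-dienoate 7 (not isolated)
Conditions: LiOH·H2O (1.5 equiv), THF–H2O (3:1), 0 °C to rt; then 1 M HCl to pH 2, 0 °C, Et2O extraction; used within a day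
Reagents that add atoms: lithium hydroxide, [Li+].[OH-]
Why: Mild ester saponification (BAc2) as routinely applied to 2,3-allenoates, in which the hydrogen-free C2 excludes base-induced drift to a conjugated alkynoate and the low temperature with only a small excess of hydroxide limits conjugate hydration at the central allene carbon.

Step 5
Reactants: 8 2-butylbuta-2,3-dienoic acid
Product: 9 4-bromo-3-butylfuran-2(5H)-one
Conditions: CuBr2 (3 equiv), acetone–H2O (2:1), 65 °C, 6 h
Reagents that add atoms: copper dibromide, [Cu+2].[Br-].[Br-]
Why: CuBr2 acts as a two-electron Br+ source (two CuBr2 end as two CuBr, divalent to monovalent copper): it engages the terminal C3=C4 π bond of the allene, bromine is delivered to the central sp carbon and the carboxyl oxygen attacks the CH2 terminus from the opposite face, so the lactone bonds C4–Br and O1–C5 form in one event and loss of the carboxyl proton gives 9 with its C3=C4 alkene already conjugated to the carbonyl. The closest known reaction type is the CuX2-mediated halolactonisation of 2,3-allenoic acids to 4-halofuran-2(5H)-ones. The ring closes in the 5-endo-trig mode, which is easy here because the p orbitals of the terminal π bond lie in the plane of the C2 substituents, so the carboxyl oxygen reaches the terminus without twisting. No stereocentre is created. The step needs bromine at the central carbon with O-closure at the terminus instead of dibromide formation, hydration or attack on the C2=C3 bond, and the carboxyl group secures this because it depletes the C2=C3 bond electronically and holds the only nucleophile placed to trap the activated terminus intramolecularly. The unsubstituted CH2 terminus supports positive charge poorly, hence the warm polar medium and the excess of CuBr2, while the product, a β-bromo enoate, is too electron-poor to be brominated again.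

Step 6
Reactants: 9 4-bromo-3-butylfuran-2(5H)-one
Product: 10 [(4-bromo-3-butylfuran-2-yl)oxy](tert-butyl)dimethylsilane
Conditions: TBSOTf (1.2 equiv), Et3N (1.5 equiv), CH2Cl2, 0 °C, 1 h; pentane, cold aq NaHCO3 wash, dry; used crude under argon
Reagents that add atoms: tert-butyldimethylsilyl trifluoromethanesulfonate, CC(C)(C)[Si](C)(C)OS(=O)(=O)C(F)(F)F
Why: Soft enolisation and O-silylation of a butenolide to a 2-silyloxyfuran, well known for 4-bromofuran-2(5H)-ones, in which silylation of the carbonyl oxygen acidifies the C5 methylene, Et3N removes one C5–H and aromatisation to the furan drives the reaction while the vinylic C–Br bond stays untouched.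

Step 7
Reactants: 10 [(4-bromo-3-butylfuran-2-yl)oxy](tert-butyl)dimethylsilane; 11 carbon tetrabromide
Product: 12 4-bromo-3-butyl-5-(tribromomethyl)furan-2(5H)-one (racemic)
Conditions: 11 (3 equiv), Et3B (0.3 equiv, 1 M in hexane), dry air (slow syringe feed), 2,6-di-tert-butylpyridine (0.2 equiv, acid trap), CH2Cl2, −40 °C, 2 h; cold concentration, short silica plug
Reagents that add atoms: none
Why: Proposed new method: ethyl radicals from Et3B and O2 abstract bromine from 11 to give the electrophilic tribromomethyl radical, which adds to the unsubstituted, electron-rich C5 of the silyloxyfuran and leaves an allyl radical with spin at C2 between two oxygens; this strongly reducing radical passes an electron to (or takes a bromine atom from) a further molecule of 11, which regenerates the chain carrier, and bromide strips the silyl group from the resulting silyloxocarbenium ion to restore the butenolide with C5 formed racemic; the closest known reaction type is the Et3B- or metal-initiated radical polyhaloalkylation of silyl enol ethers and ketene silyl acetals (Kharasch-type addition followed by loss of silyl halide), extended here to the vinylogous position of a 2-silyloxyfuran and to CBr4, and the excess of 11, the low temperature and a live chain are what should hold back ionic bromination at C5.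

Step 8
Reactants: 12 4-bromo-3-butyl-5-(tribromomethyl)furan-2(5H)-one
Product: 13 4-bromo-3-butyl-5-(dibromomethylidene)furan-2(5H)-one (target)
Conditions: iPr2NEt (1.2 equiv), CH2Cl2, 0 °C, 20 min; cold dilute citric acid wash
Reagents that add atoms: none
Why: E1cB dehydrobromination, the reaction type by which α-(trihalomethyl) carbonyl compounds give β,β-dihalo enones, here in vinylogous form, in which the amine removes the doubly activated C5–H, the 2-oxidofuran expels bromide from the CBr3 group and the racemic centre vanishes, while the hindered base, low temperature and short contact protect the electrophilic product from amine addition–elimination.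

Compound list
1 | ethyl 2-bromohexanoate (racemic) | CCCCC(Br)C(=O)OCC | starting material
2 | (1-ethoxy-1-oxohexan-2-yl)triphenylphosphonium bromide (racemic) | CCCCC(C(=O)OCC)[P+](c1ccccc1)(c1ccccc1)c1ccccc1.[Br-] | intermediate
3 | ethyl 2-(triphenyl-λ5-phosphanylidene)hexanoate | CCCCC(C(=O)OCC)=P(c1ccccc1)(c1ccccc1)c1ccccc1 | intermediate
4 | acetyl chloride | CC(=O)Cl | starting material
5 | ketene (not isolated) | C=C=O | intermediate
6 | ethyl 2-butylbuta-2,3-dienoate | CCCCC(=C=C)C(=O)OCC | intermediate
7 | lithium 2-butylbuta-2,3-dienoate (not isolated) | CCCCC(=C=C)C(=O)[O-].[Li+] | intermediate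
8 | 2-butylbuta-2,3-dienoic acid | CCCCC(=C=C)C(=O)O | intermediate
9 | 4-bromo-3-butylfuran-2(5H)-one | CCCCC1=C(Br)COC1=O | intermediate
10 | [(4-bromo-3-butylfuran-2-yl)oxy](tert-butyl)dimethylsilane | CCCCc1c(Br)coc1O[Si](C)(C)C(C)(C)C | intermediate
11 | carbon tetrabromide | BrC(Br)(Br)Br | starting material
12 | 4-bromo-3-butyl-5-(tribromomethyl)furan-2(5H)-one (racemic) | CCCCC1=C(Br)C(C(Br)(Br)Br)OC1=O | intermediate
13 | 4-bromo-3-butyl-5-(dibromomethylidene)furan-2(5H)-one | CCCCC1=C(Br)C(=C(Br)Br)OC1=O | target

Total step count: 8. Longest linear sequence: 8 steps (from 1 to 13).

Steps most likely to fail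

Step 7. Ionic transfer of bromine from CBr4 to C5 may outrun the radical chain. The chain may also stall because the stabilised adduct radical propagates poorly, or traces of acid may protodesilylate the furan. The fallback uses known chemistry, sets out from 10 and returns to the route at 13. It brings in the exocyclic carbon as CH2 and installs its bromines afterwards. A vinylogous Mannich reaction of 10 with dimethyl(methylidene)ammonium iodide (CH2Cl2, rt) should give 4-bromo-3-butyl-5-[(dimethylamino)methyl]furan-2(5H)-one F1. Methyl iodide should quaternise it to [(3-bromo-4-butyl-5-oxo-2,5-dihydrofuran-2-yl)methyl]trimethylammonium iodide F2. Aqueous NaHCO3/CH2Cl2 should then bring about Hofmann-type elimination to 4-bromo-3-butyl-5-methylidenefuran-2(5H)-one F3. Br2 (CH2Cl2, 0 °C) should add to the exocyclic enol-ester alkene to give 4,5-dibromo-5-(bromomethyl)-3-butylfuran-2(5H)-one F4. iPr2NEt should dehydrobrominate this to (Z)-4-bromo-5-(bromomethylidene)-3-butylfuran-2(5H)-one F5, whose geometry is of no consequence. A second addition of Br2 should give 4,5-dibromo-3-butyl-5-(dibromomethyl)furan-2(5H)-one F6, and a second treatment with iPr2NEt should deliver 13.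

Step 5. Capture at the unsubstituted terminus may be sluggish. Plain dibromination or hydration of the allene, or acid-induced bromine-free cycloisomerisation, could then compete with ring closure. The fallback sets out from 1 and returns at 9. It builds the ring first as a tetronic acid and introduces bromine by replacing the enol oxygen. A Blaise reaction of 1 with activated zinc dust and 2-[(trimethylsilyl)oxy]acetonitrile (THF, reflux, slow addition of 1) should give, as its bromozinc chelate, ethyl (Z)-3-amino-2-butyl-4-[(trimethylsilyl)oxy]but-2-enoate F7. Aqueous HCl should convert this in one operation into 3-butyl-4-hydroxyfuran-2(5H)-one F8. Vilsmeier-type bromodehydroxylation with oxalyl dibromide and DMF (CH2Cl2, 0 °C to rt) should then give 9.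

Step 4. Hydroxide may add to the central allene carbon, causing hydration followed by cleavage or decarboxylation. The free acid may also degrade during isolation and storage. The fallback sets out from 6 and returns at 9 without liberating the acid. It is the direct aqueous halolactonisation of the 2,3-allenoate with CuBr2 (EtOH–H2O, 80 °C). The ester carbonyl oxygen closes on the allene terminus and water removes the ethyl group from the cyclic oxocarbenium ion. No new compound is made on the way.

Further compounds
F1 | step 7 | 4-bromo-3-butyl-5-[(dimethylamino)methyl]furan-2(5H)-one (racemic) | CCCCC1=C(Br)C(CN(C)C)OC1=O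
F2 | step 7 | [(3-bromo-4-butyl-5-oxo-2,5-dihydrofuran-2-yl)methyl]trimethylammonium iodide (racemic) | CCCCC1=C(Br)C(C[N+](C)(C)C)OC1=O.[I-]
F3 | step 7 | 4-bromo-3-butyl-5-methylidenefuran-2(5H)-one | CCCCC1=C(Br)C(=C)OC1=O
F4 | step 7 | 4,5-dibromo-5-(bromomethyl)-3-butylfuran-2(5H)-one (racemic) | CCCCC1=C(Br)C(Br)(CBr)OC1=O
F5 | step 7 | (Z)-4-bromo-5-(bromomethylidene)-3-butylfuran-2(5H)-one | CCCCC1=C(Br)/C(=C/Br)OC1=O
F6 | step 7 | 4,5-dibromo-3-butyl-5-(dibromomethyl)furan-2(5H)-one (racemic) | CCCCC1=C(Br)C(Br)(C(Br)Br)OC1=O
F7 | step 5 | ethyl (Z)-3-amino-2-butyl-4-[(trimethylsilyl)oxy]but-2-enoate | CCCC/C(C(=O)OCC)=C(/N)CO[Si](C)(C)C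
F8 | step 5 | 3-butyl-4-hydroxyfuran-2(5H)-one | CCCCC1=C(O)COC1=O
F0 | step 4 | none | none
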